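**Retrosynthetic overview**
- The 1,3-diketone is cut between its CH2 and the carbonyl on ring A: a Claisen condensation joins a ring A methyl benzoate to the enolate of silyl-protected 4'-hydroxyacetophenone (ring B is bought).
- The strategy rests on ring A carrying four contiguous substituents, C1' (acyl), C2' (OMe), C3' (prenyl) and C4' (OH), beside an unsubstituted C5'–C6' edge.
- Ring A is cut at C3'–C4' and C5'–C6'. C1', C2', C3' and C6' come from C5, C4, C3 and C6 of a 4-methoxy-3-prenyl-2-pyrone-5-carboxylate, and C4' and C5' come from ketene bis(trimethylsilyl) acetal, with loss of carbon dioxide and silanol.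
- The pyrone is built from dimethyl acetonedicarboxylate and trimethyl orthoformate, then prenylated at C3 and methylated at O4.
- Ring order: the sacrificial pyrone ring first, then ring A by cycloaddition and decarboxylation.

Key step: step 5

Assumption: the target is drawn as the diketo tautomer and should exist in equilibrium with its chelated enol; it has no stereocentre, so the route sets none.

**Route**

Step 1
Reactants: 1 dimethyl 1,3-acetonedicarboxylate; 2 trimethyl orthoformate
Product: 4 methyl 4-hydroxy-2-oxo-2H-pyran-5-carboxylate, via dimethyl 2-(methoxymethylene)-3-oxopentanedioate 3 (not isolated)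
Conditions: HC(OMe)3 (1.1 equiv), Ac2O, 120 °C; concentrate; then 2 M HCl, rt
Reagents that add atoms: water, O
Why: Alkoxymethylenation of one active methylene with orthoformate and acetic anhydride gives the enol ether, which acid hydrolyses to the hydroxymethylene ketoester that lactonises onto the distal ester, the standard entry to 4-hydroxy-2-pyrone-5-carboxylates.

Step 2
Reactants: 4 methyl 4-hydroxy-2-oxo-2H-pyran-5-carboxylate; 5 prenyl bromide
Product: 6 methyl 4-hydroxy-3-(3-methylbut-2-enyl)-2-oxo-2H-pyran-5-carboxylate
Conditions: DBU (1.0 equiv, premixed with 4), Pd(PPh3)4 (5 mol %), THF, 50 °C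
Reagents that add atoms: none
Why: In this Tsuji–Trost allylation the soft pyronate should attack the unsubstituted terminus of the 1,1-dimethylallyl ligand through C3, its only C–H nucleophilic carbon, and O-allylation is reversible under zerovalent palladium whereas C-allylation is not.

Step 3
Reactants: 6 methyl 4-hydroxy-3-(3-methylbut-2-enyl)-2-oxo-2H-pyran-5-carboxylate
Product: 7 methyl 4-methoxy-3-(3-methylbut-2-enyl)-2-oxo-2H-pyran-5-carboxylate
Conditions: Me2SO4, K2CO3, acetone, reflux
Reagents that add atoms: dimethyl sulfate, COS(=O)(=O)OC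
Why: O-methylation of the vinylogous acid with a hard methylating agent and K2CO3 should give the 4-methoxy-2-pyrone, since C-methylation at the already substituted C3 would break the pyrone conjugation.

Step 4
Reactants: 8 trimethylsilyl acetate
Product: 10 1,1-bis(trimethylsilyloxy)ethene, via lithium enolate of trimethylsilyl acetate 9 (not isolated)
Conditions: LiN(iPr)2 (commercial solution), THF, −78 °C; then Me3SiCl, −78 °C to rt; distil
Reagents that add atoms: chlorotrimethylsilane, C[Si](C)(C)Cl
Why: Kinetic deprotonation of the silyl ester and O-silylation of its enolate is the usual preparation of ketene bis(silyl) acetals.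

Step 5
Reactants: 7 methyl 4-methoxy-3-(3-methylbut-2-enyl)-2-oxo-2H-pyran-5-carboxylate; 10 1,1-bis(trimethylsilyloxy)ethene
Product: 14 methyl 4-hydroxy-2-methoxy-3-(3-methylbut-2-enyl)benzoate, via bicyclic lactone adduct 11 (not isolated), via cyclohexadiene acetal 12 (not isolated), via aryl trimethylsilyl ether 13 (not isolated)
Conditions: 10 (4 equiv), toluene, sealed tube, 120–150 °C; then 1 M HCl, THF, rt
Reagents that add atoms: none
Why: Proposed new method: the nucleophilic CH2 of 10 should attack C6 of pyrone 7, which is the β-carbon of the alkoxyacrylate formed with the 5-ester and the terminus of the dienyl lactone, and the silyloxy-stabilised cationic carbon should then close onto C3, in a concerted asynchronous or stepwise (4+2) addition, to give the bicyclo[2.2.2] lactone 11. Cycloreversion should expel carbon dioxide to give cyclohexadiene 12, 1,2-elimination of trimethylsilanol across the acetal carbon and its CH2 neighbour should aromatise it to silyl ether 13, and dilute acid should free phenol 14. The closest known reaction type is the inverse-electron-demand Diels–Alder reaction of methyl coumalate and 3-alkoxycarbonyl-2-pyrones with ketene acetals and enol ethers, which gives benzoates after loss of carbon dioxide and alcohol; the donor 4-methoxy group and the 3-prenyl group of 7 are the untested part and are the reason for heat and excess acetal. Ring A is closed by an intermolecular (4+2) annulation that forms C3'–C4' and C5'–C6' in one operation, and no stereocentre remains because the two bridgehead centres of 11 are erased on aromatisation. The step needs the regiochemistry CH2 to C6 and acetal carbon to C3, which the 5-ester secures by polarising the diene, and the elimination can only expel silanol because the methoxy-bearing carbon is already sp2 in 12.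

Step 6
Reactants: 14 methyl 4-hydroxy-2-methoxy-3-(3-methylbut-2-enyl)benzoate
Product: 15 methyl 4-(tert-butyldimethylsilyloxy)-2-methoxy-3-(3-methylbut-2-enyl)benzoate
Conditions: TBSCl, imidazole, DMF, rt
Reagents that add atoms: tert-butyldimethylsilyl chloride, CC(C)(C)[Si](C)(C)Cl
Why: Imidazole-mediated silylation of the phenol masks the acidic OH, which would otherwise form a phenoxide and deactivate the benzoate in the Claisen condensation.

Step 7
Reactants: 16 4'-hydroxyacetophenone
Product: 17 4'-(tert-butyldimethylsilyloxy)acetophenone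
Conditions: TBSCl, imidazole, DMF, rt
Reagents that add atoms: tert-butyldimethylsilyl chloride, CC(C)(C)[Si](C)(C)Cl
Why: Silyl ether formation on the phenol lets the methyl ketone be enolised cleanly with one equivalent of amide base.

Step 8
Reactants: 15 methyl 4-(tert-butyldimethylsilyloxy)-2-methoxy-3-(3-methylbut-2-enyl)benzoate; 17 4'-(tert-butyldimethylsilyloxy)acetophenone
Product: 19 1-[4-(tert-butyldimethylsilyloxy)-2-methoxy-3-(3-methylbut-2-enyl)phenyl]-3-[4-(tert-butyldimethylsilyloxy)phenyl]propane-1,3-dione, via lithium enolate of the silyloxyacetophenone 18 (not isolated)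
Conditions: LiN(SiMe3)2 (2.4 equiv), 17 (1.1 equiv), THF, −78 °C; then 15, −78 °C to rt; 1 M HCl, 0 °C
Reagents that add atoms: none
Why: In this crossed Claisen condensation the ketone enolate adds to the non-enolisable benzoate, and the second equivalent of base deprotonates the 1,3-diketone and so pulls the equilibrium forward.

Step 9
Reactants: 19 1-[4-(tert-butyldimethylsilyloxy)-2-methoxy-3-(3-methylbut-2-enyl)phenyl]-3-[4-(tert-butyldimethylsilyloxy)phenyl]propane-1,3-dione
Product: 20 1-[4-hydroxy-2-methoxy-3-(3-methylbut-2-enyl)phenyl]-3-(4-hydroxyphenyl)propane-1,3-dione (CNP0308388.0)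
Conditions: Bu4NF (2.2 equiv), AcOH (2.2 equiv), THF, 0 °C
Reagents that add atoms: none
Why: Fluoride cleaves both aryl silyl ethers, and the acetic acid buffer keeps the medium near neutral so that the diketone and the prenyl group are left untouched.

**Compound list**
1 | dimethyl 1,3-acetonedicarboxylate (dimethyl 3-oxopentanedioate) | COC(=O)CC(=O)CC(=O)OC | starting material
2 | trimethyl orthoformate | COC(OC)OC | starting material
3 | dimethyl 2-(methoxymethylene)-3-oxopentanedioate (alkene geometry not defined) | COC=C(C(=O)OC)C(=O)CC(=O)OC | intermediate (not isolated)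
4 | methyl 4-hydroxy-2-oxo-2H-pyran-5-carboxylate | COC(=O)C1=COC(=O)C=C1O | intermediate
5 | prenyl bromide (1-bromo-3-methylbut-2-ene) | CC(C)=CCBr | starting material
6 | methyl 4-hydroxy-3-(3-methylbut-2-enyl)-2-oxo-2H-pyran-5-carboxylate | COC(=O)C1=COC(=O)C(CC=C(C)C)=C1O | intermediate
7 | methyl 4-methoxy-3-(3-methylbut-2-enyl)-2-oxo-2H-pyran-5-carboxylate | COC(=O)C1=COC(=O)C(CC=C(C)C)=C1OC | intermediate
8 | trimethylsilyl acetate | CC(=O)O[Si](C)(C)C | starting material
9 | lithium enolate of trimethylsilyl acetate | [Li]OC(=C)O[Si](C)(C)C | intermediate (not isolated)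
10 | 1,1-bis(trimethylsilyloxy)ethene | C=C(O[Si](C)(C)C)O[Si](C)(C)C | intermediate
11 | methyl 5-methoxy-4-(3-methylbut-2-enyl)-3-oxo-8,8-bis(trimethylsilyloxy)-2-oxabicyclo[2.2.2]oct-5-ene-6-carboxylate (racemic; the two bridgehead centres are fixed relative to each other by the bicycle) | COC(=O)C1=C(OC)C2(CC=C(C)C)C(=O)OC1CC2(O[Si](C)(C)C)O[Si](C)(C)C | intermediate (not isolated)
12 | methyl 6-methoxy-5-(3-methylbut-2-enyl)-4,4-bis(trimethylsilyloxy)cyclohexa-1,5-diene-1-carboxylate | COC(=O)C1=CCC(O[Si](C)(C)C)(O[Si](C)(C)C)C(CC=C(C)C)=C1OC | intermediate (not isolated)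
13 | methyl 2-methoxy-3-(3-methylbut-2-enyl)-4-(trimethylsilyloxy)benzoate | COC(=O)c1ccc(O[Si](C)(C)C)c(CC=C(C)C)c1OC | intermediate (not isolated)
14 | methyl 4-hydroxy-2-methoxy-3-(3-methylbut-2-enyl)benzoate | COC(=O)c1ccc(O)c(CC=C(C)C)c1OC | intermediate
15 | methyl 4-(tert-butyldimethylsilyloxy)-2-methoxy-3-(3-methylbut-2-enyl)benzoate | COC(=O)c1ccc(O[Si](C)(C)C(C)(C)C)c(CC=C(C)C)c1OC | intermediate
16 | 4'-hydroxyacetophenone | CC(=O)c1ccc(O)cc1 | starting material
17 | 4'-(tert-butyldimethylsilyloxy)acetophenone | CC(=O)c1ccc(O[Si](C)(C)C(C)(C)C)cc1 | intermediate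
18 | lithium enolate of 4'-(tert-butyldimethylsilyloxy)acetophenone | [Li]OC(=C)c1ccc(O[Si](C)(C)C(C)(C)C)cc1 | intermediate (not isolated)
19 | 1-[4-(tert-butyldimethylsilyloxy)-2-methoxy-3-(3-methylbut-2-enyl)phenyl]-3-[4-(tert-butyldimethylsilyloxy)phenyl]propane-1,3-dione | COc1c(C(=O)CC(=O)c2ccc(O[Si](C)(C)C(C)(C)C)cc2)ccc(O[Si](C)(C)C(C)(C)C)c1CC=C(C)C | intermediate
20 | 1-[4-hydroxy-2-methoxy-3-(3-methylbut-2-enyl)phenyl]-3-(4-hydroxyphenyl)propane-1,3-dione | COc1c(C(=O)CC(=O)c2ccc(O)cc2)ccc(O)c1CC=C(C)C | target

**Step count**
Total steps: 9. Longest linear sequence: 7 steps (steps 1, 2, 3, 5, 6, 8, 9); steps 4 and 7 are side branches.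

**Steps most likely to fail**

Step 5 (key step, new method). The cycloaddition may not start, because the 4-methoxy group turns the pyrone into a vinylogous carbonate of low electrophilicity. Closure at the fully substituted C3 may also lose to ring opening of the zwitterion or to silyl transfer, so that no benzoate forms. The fallback uses known chemistry, sets out from prenyl bromide 5 and comes back to the route at 15. Commercial methyl 2,4-dihydroxybenzoate F1 would be C-prenylated with 5 in aqueous KOH at room temperature, at the carbon between the two hydroxyl groups, to give methyl 2,4-dihydroxy-3-(3-methylbut-2-enyl)benzoate F2, which is separated from its 5-prenyl isomer by chromatography. The free 4-OH would be silylated selectively with TBSCl and imidazole, the 2-OH being held in a hydrogen bond to the ester, to give methyl 4-(tert-butyldimethylsilyloxy)-2-hydroxy-3-(3-methylbut-2-enyl)benzoate F3. Methylation of the chelated 2-OH with MeI and K2CO3 in dry acetone at reflux would then give 15.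

Step 2. Attack at the substituted terminus of the allyl ligand (reverse prenylation), a second allylation at C3, or persistent O-allylation may erode the yield of the C3-prenyl pyrone. The fallback puts the prenyl group in before the ring is made; it sets out from 1 and 5 and comes back at 6. Monoalkylation of 1 with NaH and 5 in THF at 0 °C would give dimethyl 2-(3-methylbut-2-enyl)-3-oxopentanedioate F4. Condensation with HC(OMe)3 and Ac2O at 120 °C can only occur at the remaining CH2 and would give dimethyl 2-(methoxymethylene)-4-(3-methylbut-2-enyl)-3-oxopentanedioate F5. Brief treatment with dilute HCl at room temperature would lactonise this to 6.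

Step 8. Addition of the enolate to the electron-rich, ortho-substituted benzoate may be slow, so that self-condensation of the ketone and methoxide-induced loss of the silyl ethers compete. The fallback replaces the Claisen condensation by an aldol addition and oxidation; it sets out from 15 and comes back at 19. Reduction of 15 with iBu2AlH in CH2Cl2 at −78 °C would give [4-(tert-butyldimethylsilyloxy)-2-methoxy-3-(3-methylbut-2-enyl)phenyl]methanol F6. Oxidation with MnO2 in CH2Cl2 would give 4-(tert-butyldimethylsilyloxy)-2-methoxy-3-(3-methylbut-2-enyl)benzaldehyde F7. Aldol addition of enolate 18 (from 17 and LiN(iPr)2 at −78 °C) would give racemic 3-[4-(tert-butyldimethylsilyloxy)-2-methoxy-3-(3-methylbut-2-enyl)phenyl]-3-hydroxy-1-[4-(tert-butyldimethylsilyloxy)phenyl]propan-1-one F8. Dess–Martin periodinane would then oxidise the β-hydroxy ketone to 19.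

**Further compounds**
F1 | step 5 | methyl 2,4-dihydroxybenzoate (commercial) | COC(=O)c1ccc(O)cc1O
F2 | step 5 | methyl 2,4-dihydroxy-3-(3-methylbut-2-enyl)benzoate | COC(=O)c1ccc(O)c(CC=C(C)C)c1O
F3 | step 5 | methyl 4-(tert-butyldimethylsilyloxy)-2-hydroxy-3-(3-methylbut-2-enyl)benzoate | COC(=O)c1ccc(O[Si](C)(C)C(C)(C)C)c(CC=C(C)C)c1O
F4 | step 2 | dimethyl 2-(3-methylbut-2-enyl)-3-oxopentanedioate (racemic) | COC(=O)CC(=O)C(CC=C(C)C)C(=O)OC
F5 | step 2 | dimethyl 2-(methoxymethylene)-4-(3-methylbut-2-enyl)-3-oxopentanedioate (racemic; alkene geometry not defined) | COC=C(C(=O)OC)C(=O)C(CC=C(C)C)C(=O)OC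
F6 | step 8 | [4-(tert-butyldimethylsilyloxy)-2-methoxy-3-(3-methylbut-2-enyl)phenyl]methanol | COc1c(CO)ccc(O[Si](C)(C)C(C)(C)C)c1CC=C(C)C
F7 | step 8 | 4-(tert-butyldimethylsilyloxy)-2-methoxy-3-(3-methylbut-2-enyl)benzaldehyde | COc1c(C=O)ccc(O[Si](C)(C)C(C)(C)C)c1CC=C(C)C
F8 | step 8 | 3-[4-(tert-butyldimethylsilyloxy)-2-methoxy-3-(3-methylbut-2-enyl)phenyl]-3-hydroxy-1-[4-(tert-butyldimethylsilyloxy)phenyl]propan-1-one (racemic) | COc1c(C(O)CC(=O)c2ccc(O[Si](C)(C)C(C)(C)C)cc2)ccc(O[Si](C)(C)C(C)(C)C)c1CC=C(C)C
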